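**Strategy.** Both six-membered rings are traced to one enol triflate, and its carbocycle is not made as a cyclohexane. The epoxy-ring carbons C1–C6 arise by one-carbon ring expansion of (S)-4-silyloxy-2,2-dimethylcyclopentanone with diazoethane. This inserts the methyl-bearing C5 between the carbonyl carbon (future C6) and the unsubstituted α-CH2 (future C4), the quaternary C1 blocking the other side; the C3 carbinol centre is carried through unchanged. Triflation, hydroxymethylation and Sharpless epoxidation give the epoxy end group. A bromo-ylidenebutenolide linchpin, Suzuki coupling and a final Wittig olefination with the acetylenic C15 phosphonium salt (from the same triflate) complete pyrrhoxanthin.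

Key step: step 4

Remark: end-group positions are cited in carotenoid numbering (epoxy ring C1–C6 with the C7=C8 vinyl; primed locants for the acetylenic ring). Compound 7 is carried as a mixture of epimers at its methyl-bearing α-carbon, which becomes sp2 in step 5.

Step 1
Reactants: 1 2,2-dimethylcyclopentan-1-one
Product: 2 5,5-dimethylcyclopent-2-en-1-one
Conditions: IBX (2 equiv), DMSO/fluorobenzene 1:2, 70 °C
Reagents that add atoms: none
Why: IBX-mediated α,β-dehydrogenation of a ketone should desaturate the only enolisable side, because the other α-carbon is quaternary.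

Step 2
Reactants: 2 5,5-dimethylcyclopent-2-en-1-one
Product: 4 (4S)-4-hydroxy-2,2-dimethylcyclopentan-1-one, via β-boryl ketone 3 (not isolated)
Conditions: CuCl (3 mol %), NaOt-Bu (6 mol %), Josiphos-type bisphosphine (3 mol %, enantiomer chosen to give 4S), B2pin2 (1.1 equiv), MeOH (2 equiv), THF, rt; then NaBO3·4H2O, THF/H2O, rt
Reagents that add atoms: bis(pinacolato)diboron, CC1(C)OB(OC1(C)C)B1OC(C)(C)C(C)(C)O1 (boron of 3); sodium perborate, [Na+].[O-]OB=O (oxygen of 4)
Why: Copper(I)-catalysed enantioselective conjugate borylation sets the carbinol centre (later C3 and C3′) through ligand control of the β-face, and perborate oxidation of the C–B bond proceeds with retention.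

Step 3
Reactants: 4 (4S)-4-hydroxy-2,2-dimethylcyclopentan-1-one
Product: 5 (4S)-4-(tert-butyldimethylsilyloxy)-2,2-dimethylcyclopentan-1-one
Conditions: TBSCl, imidazole, DMF, 0 °C → rt
Reagents that add atoms: tert-butyldimethylsilyl chloride, CC(C)(C)[Si](C)(C)Cl
Why: Imidazole-promoted silylation of a secondary alcohol is mild enough to avoid β-elimination of the aldol-type alcohol.

Step 4
Reactants: 5 (4S)-4-(tert-butyldimethylsilyloxy)-2,2-dimethylcyclopentan-1-one
Product: 7 (4R)-4-(tert-butyldimethylsilyloxy)-2,2,6-trimethylcyclohexan-1-one (C6 epimers), via diazonium alkoxide 6 (not isolated)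
Conditions: Me3Al (1.1 equiv), CH2Cl2, −78 °C; CH3CHN2 (1.5 equiv, Et2O solution from N-ethyl-N-nitrosourea/KOH), −78 °C
Reagents that add atoms: diazoethane, CC=[N+]=[N-]
Why: Me3Al activates the carbonyl of 5, the nucleophilic carbon of diazoethane adds to give the aluminium-bound β-oxido diazonium 6, and loss of N2 is coupled to a 1,2-shift of a ring C–C bond onto the diazonium carbon, which enlarges the cyclopentanone to the cyclohexanone. The closest known reaction type is the Lewis acid-promoted diazoalkane homologation of cyclic ketones (Tiffeneau–Demjanov-type ring expansion, organoaluminium variant). No ring is closed by cyclisation: the six-membered ring arises by insertion of the CHMe carbon into the C1–C5 bond of the five-membered ring. The silyloxy-bearing centre is a spectator and becomes C3 of the end group unchanged, while the new methine (future C5) forms as an epimer mixture that step 5 erases. The step needs migration of the α-CH2 and not of the quaternary α-carbon, and it must stop after one insertion. The first should follow from the steric preference of this reaction for the less substituted carbon, the second from the product being a doubly α-branched ketone that is far less electrophilic than 5.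

Step 5
Reactants: 7 (4R)-4-(tert-butyldimethylsilyloxy)-2,2,6-trimethylcyclohexan-1-one
Product: 9 (4R)-4-(tert-butyldimethylsilyloxy)-2,6,6-trimethylcyclohex-1-en-1-yl trifluoromethanesulfonate, via lithium enolate 8 (not isolated)
Conditions: LDA (1.3 equiv), THF, −78 → 0 °C; PhNTf2 (1.4 equiv), −78 °C → rt
Reagents that add atoms: N-phenylbis(trifluoromethanesulfonimide), FC(F)(F)S(=O)(=O)N(c1ccccc1)S(=O)(=O)C(F)(F)F
Why: Enol triflate formation can occur only through the tertiary α-C–H (the other α-carbon is quaternary), so O-sulfonylation of the single enolate gives the tetrasubstituted vinyl triflate and removes the epimeric centre.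

Step 6
Reactants: 9 (4R)-4-(tert-butyldimethylsilyloxy)-2,6,6-trimethylcyclohex-1-en-1-yl trifluoromethanesulfonate
Product: 10 [(4R)-4-(tert-butyldimethylsilyloxy)-2,6,6-trimethylcyclohex-1-en-1-yl]methanol
Conditions: Bu3SnCH2OH (1.5 equiv), Pd(PPh3)4 (5 mol %), LiCl (3 equiv), 1,4-dioxane, 100 °C
Reagents that add atoms: (tributylstannyl)methanol, CCCC[Sn](CCCC)(CCCC)CO
Why: Migita–Kosugi–Stille coupling of the vinyl triflate with hydroxymethyl transfer from tin should install C7 as the allylic alcohol in one operation.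

Step 7
Reactants: 10 [(4R)-4-(tert-butyldimethylsilyloxy)-2,6,6-trimethylcyclohex-1-en-1-yl]methanol
Product: 11 [(1R,4S,6R)-4-(tert-butyldimethylsilyloxy)-2,2,6-trimethyl-7-oxabicyclo[4.1.0]heptan-1-yl]methanol (epoxide anti to the silyloxy group)
Conditions: Ti(Oi-Pr)4 (1.0 equiv), D-(−)-diethyl tartrate (1.2 equiv), t-BuOOH (2 equiv, decane), 4 Å MS, CH2Cl2, −20 °C
Reagents that add atoms: tert-butyl hydroperoxide, CC(C)(C)OO
Why: Sharpless–Katsuki asymmetric epoxidation of the allylic alcohol sets C5 and C6 under reagent control, the D-(−)-tartrate complex delivering oxygen to the alkene face anti to the C3 silyloxy group.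

Step 8
Reactants: 11 [(1R,4S,6R)-4-(tert-butyldimethylsilyloxy)-2,2,6-trimethyl-7-oxabicyclo[4.1.0]heptan-1-yl]methanol
Product: 12 (1S,4S,6R)-4-(tert-butyldimethylsilyloxy)-2,2,6-trimethyl-7-oxabicyclo[4.1.0]heptane-1-carbaldehyde
Conditions: TPAP (5 mol %), NMO (1.5 equiv), 4 Å MS, CH2Cl2, rt
Reagents that add atoms: none
Why: Ley–Griffith oxidation converts the primary alcohol into the non-enolisable α-epoxy aldehyde under neutral conditions that leave epoxide and silyl ether intact.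

Step 9
Reactants: 12 (1S,4S,6R)-4-(tert-butyldimethylsilyloxy)-2,2,6-trimethyl-7-oxabicyclo[4.1.0]heptane-1-carbaldehyde
Product: 13 2-{(E)-2-[(1S,4S,6R)-4-(tert-butyldimethylsilyloxy)-2,2,6-trimethyl-7-oxabicyclo[4.1.0]heptan-1-yl]ethenyl}-4,4,5,5-tetramethyl-1,3,2-dioxaborolane
Conditions: Cl2CHBpin (2 equiv), CrCl2 (8 equiv), LiI (4 equiv), THF, rt
Reagents that add atoms: 2-(dichloromethyl)-4,4,5,5-tetramethyl-1,3,2-dioxaborolane, CC1(C)OB(OC1(C)C)C(Cl)Cl
Why: Takai–Utimoto chromium(II) olefination with the gem-dichromium boryl reagent should give the (E)-alkenylboronate (C7=C8) through anti elimination of the β-oxido chromium adduct.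

Step 10
Reactants: 13 2-{(E)-2-[(1S,4S,6R)-4-(tert-butyldimethylsilyloxy)-2,2,6-trimethyl-7-oxabicyclo[4.1.0]heptan-1-yl]ethenyl}-4,4,5,5-tetramethyl-1,3,2-dioxaborolane
Product: 14 (1R,3S,6S)-1,5,5-trimethyl-6-[(E)-2-(4,4,5,5-tetramethyl-1,3,2-dioxaborolan-2-yl)ethenyl]-7-oxabicyclo[4.1.0]heptan-3-ol
Conditions: TBAF (1.2 equiv), THF, 0 °C → rt
Reagents that add atoms: none
Why: Fluoride cleavage of the TBS ether frees the C3 hydroxyl at a stage where only a pinacol boronate and a base-stable epoxide are present.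

Step 11
Reactants: 15 propiolic acid
Product: 16 (E)-2,3-dibromoprop-2-enoic acid
Conditions: Br2 (1.0 equiv), CHCl3, 0 °C → rt, dark
Reagents that add atoms: bromine, BrBr
Why: Electrophilic anti addition of bromine to the alkyne gives the (E)-dibromide, which places the β-bromine cis to the carboxyl group.

Step 12
Reactants: 16 (E)-2,3-dibromoprop-2-enoic acid; 17 (E)-3-methylpent-2-en-4-yn-1-ol
Product: 19 (5Z)-3-bromo-5-[(2E)-4-hydroxy-2-methylbut-2-en-1-ylidene]furan-2(5H)-one, via bromo-enynoic acid 18 (not isolated)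
Conditions: PdCl2(PPh3)2 (5 mol %), CuI (10 mol %), Et3N (4 equiv), MeCN, rt
Reagents that add atoms: none
Why: Tandem Sonogashira coupling at the more reactive β-C–Br bond and metal-promoted 5-exo-dig anti addition of the cis carboxylate across the alkyne should give the (Z)-γ-ylidenebutenolide with the α-bromine retained.

Step 13
Reactants: 14 (1R,3S,6S)-1,5,5-trimethyl-6-[(E)-2-(4,4,5,5-tetramethyl-1,3,2-dioxaborolan-2-yl)ethenyl]-7-oxabicyclo[4.1.0]heptan-3-ol; 19 (5Z)-3-bromo-5-[(2E)-4-hydroxy-2-methylbut-2-en-1-ylidene]furan-2(5H)-one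
Product: 20 (5Z)-3-{(E)-2-[(1S,4S,6R)-4-hydroxy-2,2,6-trimethyl-7-oxabicyclo[4.1.0]heptan-1-yl]ethenyl}-5-[(2E)-4-hydroxy-2-methylbut-2-en-1-ylidene]furan-2(5H)-one
Conditions: Pd2(dba)3 (2.5 mol %), AsPh3 (20 mol %), Ag2O (1.5 equiv), THF/H2O 8:1, rt
Reagents that add atoms: none
Why: Silver(I) oxide-promoted Suzuki–Miyaura coupling of the activated α-bromobutenolide with the (E)-alkenylboronate proceeds with retention of both alkene geometries and without strong base, and the hindered tetrasubstituted vinyl epoxide should not be ionised by Pd(0) at room temperature.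

Step 14
Reactants: 20 (5Z)-3-{(E)-2-[(1S,4S,6R)-4-hydroxy-2,2,6-trimethyl-7-oxabicyclo[4.1.0]heptan-1-yl]ethenyl}-5-[(2E)-4-hydroxy-2-methylbut-2-en-1-ylidene]furan-2(5H)-one
Product: 21 (2E,4Z)-4-[4-{(E)-2-[(1S,4S,6R)-4-hydroxy-2,2,6-trimethyl-7-oxabicyclo[4.1.0]heptan-1-yl]ethenyl}-5-oxofuran-2(5H)-ylidene]-2-methylbut-2-enal
Conditions: MnO2 (20 equiv), CH2Cl2, rt
Reagents that add atoms: none
Why: Manganese dioxide oxidises only the primary allylic alcohol, since the secondary ring alcohol is not allylic.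

Step 15
Reactants: 21 (2E,4Z)-4-[4-{(E)-2-[(1S,4S,6R)-4-hydroxy-2,2,6-trimethyl-7-oxabicyclo[4.1.0]heptan-1-yl]ethenyl}-5-oxofuran-2(5H)-ylidene]-2-methylbut-2-enal
Product: 22 (2E,4E,6Z)-6-[4-{(E)-2-[(1S,4S,6R)-4-hydroxy-2,2,6-trimethyl-7-oxabicyclo[4.1.0]heptan-1-yl]ethenyl}-5-oxofuran-2(5H)-ylidene]-4-methylhexa-2,4-dienal
Conditions: Ph3P=CHCHO (1.2 equiv), toluene, 70 °C
Reagents that add atoms: (triphenylphosphoranylidene)acetaldehyde, O=CC=P(c1ccccc1)(c1ccccc1)c1ccccc1
Why: Wittig reaction with the stabilised formylmethylene ylide should give the (E)-enal two-carbon homologue, the more extended product being less electrophilic than 21.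

Step 16
Reactants: 9 (4R)-4-(tert-butyldimethylsilyloxy)-2,6,6-trimethylcyclohex-1-en-1-yl trifluoromethanesulfonate
Product: 23 (1R)-3,5,5-trimethyl-4-{[(trifluoromethyl)sulfonyl]oxy}cyclohex-3-en-1-yl acetate
Conditions: Ac2O (3 equiv), Sc(OTf)3 (5 mol %), MeCN, 0 °C → rt
Reagents that add atoms: acetic anhydride, CC(=O)OC(C)=O
Why: Lewis acid-catalysed acetolysis of the silyl ether (O-acylation, then loss of silyl acetate) exchanges TBS for acetyl without breaking the C–O bond, so the configuration is retained.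

Step 17
Reactants: 23 (1R)-3,5,5-trimethyl-4-{[(trifluoromethyl)sulfonyl]oxy}cyclohex-3-en-1-yl acetate; 17 (E)-3-methylpent-2-en-4-yn-1-ol
Product: 24 (1R)-4-[(3E)-5-hydroxy-3-methylpent-3-en-1-yn-1-yl]-3,5,5-trimethylcyclohex-3-en-1-yl acetate
Conditions: Pd(PPh3)4 (5 mol %), CuI (10 mol %), i-Pr2NH (3 equiv), DMF, rt → 45 °C
Reagents that add atoms: none
Why: Sonogashira coupling of the vinyl triflate with the terminal alkyne builds the 7′,8′-didehydro end group with the (E)-enyne geometry of 17.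

Step 18
Reactants: 24 (1R)-4-[(3E)-5-hydroxy-3-methylpent-3-en-1-yn-1-yl]-3,5,5-trimethylcyclohex-3-en-1-yl acetate
Product: 25 {(2E)-5-[(4R)-4-acetoxy-2,6,6-trimethylcyclohex-1-en-1-yl]-3-methylpent-2-en-4-yn-1-yl}triphenylphosphonium bromide
Conditions: PPh3·HBr (1.05 equiv), CH2Cl2, rt
Reagents that add atoms: triphenylphosphine hydrobromide, [Br-].[PH+](c1ccccc1)(c1ccccc1)c1ccccc1
Why: Acid-mediated substitution of the primary allylic alcohol by triphenylphosphine (the standard preparation of carotenoid Wittig salts) should occur at the primary terminus and keep the conjugated (E)-enyne.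

Step 19
Reactants: 25 {(2E)-5-[(4R)-4-acetoxy-2,6,6-trimethylcyclohex-1-en-1-yl]-3-methylpent-2-en-4-yn-1-yl}triphenylphosphonium bromide; 22 (2E,4E,6Z)-6-[4-{(E)-2-[(1S,4S,6R)-4-hydroxy-2,2,6-trimethyl-7-oxabicyclo[4.1.0]heptan-1-yl]ethenyl}-5-oxofuran-2(5H)-ylidene]-4-methylhexa-2,4-dienal
Product: 28 pyrrhoxanthin, via phosphonium ylide 26 (not isolated), via Z-isomer 27 (not isolated)
Conditions: 25 (1.3 equiv), NaHMDS (1.25 equiv), THF, −78 °C; 22, −78 → 0 °C; crude in benzene, rt, Ar, dark (Z → E equilibration)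
Reagents that add atoms: none
Why: Wittig olefination of the semi-stabilised allylic ylide with the polyenal forms the last C=C as an E/Z mixture, and the Z isomer should equilibrate thermally to the all-E polyene while the (Z)-ylidene lactone, the stable form, is kept.

**Compound list**

1 | 2,2-dimethylcyclopentan-1-one | CC1(C)CCCC1=O | starting material
2 | 5,5-dimethylcyclopent-2-en-1-one | CC1(C)CC=CC1=O | intermediate
3 | (4S)-2,2-dimethyl-4-(4,4,5,5-tetramethyl-1,3,2-dioxaborolan-2-yl)cyclopentan-1-one (not isolated) | CC1(C)C[C@H](B2OC(C)(C)C(C)(C)O2)CC1=O | intermediate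
4 | (4S)-4-hydroxy-2,2-dimethylcyclopentan-1-one | CC1(C)C[C@H](O)CC1=O | intermediate
5 | (4S)-4-(tert-butyldimethylsilyloxy)-2,2-dimethylcyclopentan-1-one | CC1(C)C[C@H](O[Si](C)(C)C(C)(C)C)CC1=O | intermediate
6 | (4S)-4-(tert-butyldimethylsilyloxy)-1-(1-diazonioethyl)-2,2-dimethylcyclopentan-1-olate, aluminium-bound in the flask (not isolated) | CC([N+]#N)C1([O-])C[C@@H](O[Si](C)(C)C(C)(C)C)CC1(C)C | intermediate
7 | (4R)-4-(tert-butyldimethylsilyloxy)-2,2,6-trimethylcyclohexan-1-one, C6 epimers | CC1C[C@@H](O[Si](C)(C)C(C)(C)C)CC(C)(C)C1=O | intermediate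
8 | lithium (4R)-4-(tert-butyldimethylsilyloxy)-2,6,6-trimethylcyclohex-1-en-1-olate (not isolated) | CC1=C([O-])C(C)(C)C[C@H](O[Si](C)(C)C(C)(C)C)C1.[Li+] | intermediate
9 | (4R)-4-(tert-butyldimethylsilyloxy)-2,6,6-trimethylcyclohex-1-en-1-yl trifluoromethanesulfonate | CC1=C(OS(=O)(=O)C(F)(F)F)C(C)(C)C[C@H](O[Si](C)(C)C(C)(C)C)C1 | intermediate
10 | [(4R)-4-(tert-butyldimethylsilyloxy)-2,6,6-trimethylcyclohex-1-en-1-yl]methanol | CC1=C(CO)C(C)(C)C[C@H](O[Si](C)(C)C(C)(C)C)C1 | intermediate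
11 | [(1R,4S,6R)-4-(tert-butyldimethylsilyloxy)-2,2,6-trimethyl-7-oxabicyclo[4.1.0]heptan-1-yl]methanol | OC[C@@]12O[C@]1(C)C[C@@H](O[Si](C)(C)C(C)(C)C)CC2(C)C | intermediate
12 | (1S,4S,6R)-4-(tert-butyldimethylsilyloxy)-2,2,6-trimethyl-7-oxabicyclo[4.1.0]heptane-1-carbaldehyde | O=C[C@@]12O[C@]1(C)C[C@@H](O[Si](C)(C)C(C)(C)C)CC2(C)C | intermediate
13 | 2-{(E)-2-[(1S,4S,6R)-4-(tert-butyldimethylsilyloxy)-2,2,6-trimethyl-7-oxabicyclo[4.1.0]heptan-1-yl]ethenyl}-4,4,5,5-tetramethyl-1,3,2-dioxaborolane | CC1(C)OB(/C=C/[C@@]23O[C@]2(C)C[C@@H](O[Si](C)(C)C(C)(C)C)CC3(C)C)OC1(C)C | intermediate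
14 | (1R,3S,6S)-1,5,5-trimethyl-6-[(E)-2-(4,4,5,5-tetramethyl-1,3,2-dioxaborolan-2-yl)ethenyl]-7-oxabicyclo[4.1.0]heptan-3-ol | CC1(C)OB(/C=C/[C@@]23O[C@]2(C)C[C@@H](O)CC3(C)C)OC1(C)C | intermediate
15 | propiolic acid | C#CC(=O)O | starting material
16 | (E)-2,3-dibromoprop-2-enoic acid | OC(=O)/C(Br)=C\Br | intermediate
17 | (E)-3-methylpent-2-en-4-yn-1-ol | C#C/C(C)=C/CO | starting material
18 | (2E,6E)-2-bromo-8-hydroxy-6-methylocta-2,6-dien-4-ynoic acid, alkyne cis to the carboxyl group (not isolated) | OC(=O)/C(Br)=C\C#C/C(C)=C/CO | intermediate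
19 | (5Z)-3-bromo-5-[(2E)-4-hydroxy-2-methylbut-2-en-1-ylidene]furan-2(5H)-one | OC/C=C(C)/C=C1C=C(Br)C(=O)O/1 | intermediate
20 | (5Z)-3-{(E)-2-[(1S,4S,6R)-4-hydroxy-2,2,6-trimethyl-7-oxabicyclo[4.1.0]heptan-1-yl]ethenyl}-5-[(2E)-4-hydroxy-2-methylbut-2-en-1-ylidene]furan-2(5H)-one | OC/C=C(C)/C=C1C=C(/C=C/[C@@]23O[C@]2(C)C[C@@H](O)CC3(C)C)C(=O)O/1 | intermediate
21 | (2E,4Z)-4-[4-{(E)-2-[(1S,4S,6R)-4-hydroxy-2,2,6-trimethyl-7-oxabicyclo[4.1.0]heptan-1-yl]ethenyl}-5-oxofuran-2(5H)-ylidene]-2-methylbut-2-enal | O=C/C=C(C)/C=C1C=C(/C=C/[C@@]23O[C@]2(C)C[C@@H](O)CC3(C)C)C(=O)O/1 | intermediate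
22 | (2E,4E,6Z)-6-[4-{(E)-2-[(1S,4S,6R)-4-hydroxy-2,2,6-trimethyl-7-oxabicyclo[4.1.0]heptan-1-yl]ethenyl}-5-oxofuran-2(5H)-ylidene]-4-methylhexa-2,4-dienal | O=C/C=C/C=C(C)/C=C1C=C(/C=C/[C@@]23O[C@]2(C)C[C@@H](O)CC3(C)C)C(=O)O/1 | intermediate
23 | (1R)-3,5,5-trimethyl-4-{[(trifluoromethyl)sulfonyl]oxy}cyclohex-3-en-1-yl acetate | CC(=O)O[C@@H]1CC(C)=C(OS(=O)(=O)C(F)(F)F)C(C)(C)C1 | intermediate
24 | (1R)-4-[(3E)-5-hydroxy-3-methylpent-3-en-1-yn-1-yl]-3,5,5-trimethylcyclohex-3-en-1-yl acetate | CC(=O)O[C@@H]1CC(C)=C(C#C/C(C)=C/CO)C(C)(C)C1 | intermediate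
25 | {(2E)-5-[(4R)-4-acetoxy-2,6,6-trimethylcyclohex-1-en-1-yl]-3-methylpent-2-en-4-yn-1-yl}triphenylphosphonium bromide | CC(=O)O[C@@H]1CC(C)=C(C#C/C(C)=C/C[P+](c2ccccc2)(c2ccccc2)c2ccccc2)C(C)(C)C1.[Br-] | intermediate
26 | phosphonium ylide of 25 (not isolated) | CC(=O)O[C@@H]1CC(C)=C(C#C/C(C)=C/[CH-][P+](c2ccccc2)(c2ccccc2)c2ccccc2)C(C)(C)C1 | intermediate
27 | isomer of 28 with Z geometry at the newly formed CH=CH bond (not isolated) | CC(=O)O[C@@H]1CC(C)=C(C#C/C(C)=C/C=C\C=C\C=C(C)\C=C2C=C(/C=C/[C@@]34O[C@]3(C)C[C@@H](O)CC4(C)C)C(=O)O\2)C(C)(C)C1 | intermediate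
28 | pyrrhoxanthin, (3S,5R,6S,3′R) | CC(=O)O[C@@H]1CC(C)=C(C#C/C(C)=C/C=C/C=C/C=C(C)/C=C2C=C(/C=C/[C@@]34O[C@]3(C)C[C@@H](O)CC4(C)C)C(=O)O/2)C(C)(C)C1 | target

**Step count.** Total: 19 steps. Longest linear sequence: 14 steps (steps 1–10, 13–15, 19).

**Steps most likely to fail**

Step 4 (key ring expansion). The insertion may occur on the wrong side, because the β-silyloxy group lowers the migratory aptitude of the CH2 carbon relative to the quaternary carbon. Silanol may also be eliminated under Lewis acid, or the secondary diazoalkane may decompose before it adds to the hindered carbonyl. The fallback sets out from 5 and returns at 7, and is still a one-carbon ring expansion, but with the site of insertion fixed by an enol ether. LDA/TMSCl converts 5 into tert-butyl{[(1S)-4,4-dimethyl-3-(trimethylsilyloxy)cyclopent-2-en-1-yl]oxy}dimethylsilane F1. Chloro(methyl)carbenoid (from 1,1-dichloroethane and n-BuLi, −35 °C) adds to give (4S)-4-(tert-butyldimethylsilyloxy)-6-chloro-2,2,6-trimethyl-1-(trimethylsilyloxy)bicyclo[3.1.0]hexane F2. On warming in toluene this opens by loss of chloride and the silyl group to (4S)-4-(tert-butyldimethylsilyloxy)-2,6,6-trimethylcyclohex-2-en-1-one F3. Hydrogenation (H2, Pd/C, EtOAc) then gives 7.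

Step 6 (hydroxymethyl Stille coupling). Transmetalation of the sp3 stannane to the vinylpalladium flanked by a gem-dimethyl carbon and a methyl-bearing carbon may be too slow, so that reduction or hydrolysis of the triflate takes over. The fallback sets out from 9 and returns at 10. Palladium-catalysed methoxycarbonylation (Pd(OAc)2, PPh3, CO, MeOH, Et3N, DMF, 60 °C), where the small CO inserts readily, gives methyl (4R)-4-(tert-butyldimethylsilyloxy)-2,6,6-trimethylcyclohex-1-ene-1-carboxylate F4. DIBAL-H in CH2Cl2 at −78 °C reduces it to 10.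

Step 19 (final Wittig olefination). Geometry control at the new double bond may be poor and the thermal Z → E equilibration incomplete, or the ylide or base may attack the lactone and the acetate. The fallback sets out from 21 and 24 and returns at 28, joining the halves one bond further along the chain by a stereospecific sp2–sp2 coupling. Aldehyde 21 is converted with Cl2CHBpin/CrCl2/LiI into (5Z)-3-{(E)-2-[(1S,4S,6R)-4-hydroxy-2,2,6-trimethyl-7-oxabicyclo[4.1.0]heptan-1-yl]ethenyl}-5-[(2E,4E)-2-methyl-5-(4,4,5,5-tetramethyl-1,3,2-dioxaborolan-2-yl)penta-2,4-dien-1-ylidene]furan-2(5H)-one F5. Alcohol 24 is oxidised with MnO2 to (1R)-3,5,5-trimethyl-4-[(3E)-3-methyl-5-oxopent-3-en-1-yn-1-yl]cyclohex-3-en-1-yl acetate F6. Takai iodo-olefination (CHI3, CrCl2, THF) converts this into (1R)-4-[(3E,5E)-6-iodo-3-methylhexa-3,5-dien-1-yn-1-yl]-3,5,5-trimethylcyclohex-3-en-1-yl acetate F7. Suzuki–Miyaura coupling of F5 with F7 (Pd2(dba)3, AsPh3, Ag2O, THF/H2O, rt) gives 28 directly.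

**Further compounds**

F1 | step 4 | tert-butyl{[(1S)-4,4-dimethyl-3-(trimethylsilyloxy)cyclopent-2-en-1-yl]oxy}dimethylsilane | CC1(C)C[C@H](O[Si](C)(C)C(C)(C)C)C=C1O[Si](C)(C)C
F2 | step 4 | (4S)-4-(tert-butyldimethylsilyloxy)-6-chloro-2,2,6-trimethyl-1-(trimethylsilyloxy)bicyclo[3.1.0]hexane | CC1(Cl)C2[C@@H](O[Si](C)(C)C(C)(C)C)CC(C)(C)C12O[Si](C)(C)C
F3 | step 4 | (4S)-4-(tert-butyldimethylsilyloxy)-2,6,6-trimethylcyclohex-2-en-1-one | CC1=C[C@@H](O[Si](C)(C)C(C)(C)C)CC(C)(C)C1=O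
F4 | step 6 | methyl (4R)-4-(tert-butyldimethylsilyloxy)-2,6,6-trimethylcyclohex-1-ene-1-carboxylate | CC1=C(C(=O)OC)C(C)(C)C[C@H](O[Si](C)(C)C(C)(C)C)C1
F5 | step 19 | (5Z)-3-{(E)-2-[(1S,4S,6R)-4-hydroxy-2,2,6-trimethyl-7-oxabicyclo[4.1.0]heptan-1-yl]ethenyl}-5-[(2E,4E)-2-methyl-5-(4,4,5,5-tetramethyl-1,3,2-dioxaborolan-2-yl)penta-2,4-dien-1-ylidene]furan-2(5H)-one | CC1(C)OB(/C=C/C=C(C)/C=C2C=C(/C=C/[C@@]34O[C@]3(C)C[C@@H](O)CC4(C)C)C(=O)O/2)OC1(C)C
F6 | step 19 | (1R)-3,5,5-trimethyl-4-[(3E)-3-methyl-5-oxopent-3-en-1-yn-1-yl]cyclohex-3-en-1-yl acetate | CC(=O)O[C@@H]1CC(C)=C(C#C/C(C)=C/C=O)C(C)(C)C1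
F7 | step 19 | (1R)-4-[(3E,5E)-6-iodo-3-methylhexa-3,5-dien-1-yn-1-yl]-3,5,5-trimethylcyclohex-3-en-1-yl acetate | CC(=O)O[C@@H]1CC(C)=C(C#C/C(C)=C/C=C/I)C(C)(C)C1
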